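**Plan**
- The target, 8-hydroxy-2-(3-hydroxy-4,5-dimethoxyphenyl)-6,7-dimethoxychromen-4-one, is achiral, so no stereochemistry has to be set.
- Enabling feature: C2, C3 and C4 of ring C carry oxygen at both ends (O1 on C2, the carbonyl oxygen on C4) and link ring B (at C2) to ring A (at C4 via C4a). This is the C5–C4–C3 skeleton of a 3,5-diarylisoxazole.
- Retrosynthesis: cut O1–C2 (ring C opens to a 2-hydroxyaryl β-diketone), mask the diketone as an isoxazole, then cut C3–C4 and the oxygen–C2 bond to a ring-A nitrile oxide and a ring-B terminal alkyne.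
- Forward: rings A and B come from two hydroxy-dimethoxybenzaldehydes. The isoxazole ring is formed first by (3+2) cycloaddition (step 9) and opened by hydrogenolysis (step 10). Ring C closes last under acid (step 11).

Key step: step 9

Remark: aldehydes 1 and 10 are assumed to be commercial. The oxime and hydroximoyl chloride are drawn as the usual E and Z isomers, but their geometry is lost in the nitrile oxide and is of no consequence.

**Step 1**
Reactants: 1 2-hydroxy-3,4-dimethoxybenzaldehyde
Product: 2 2-(benzyloxy)-3,4-dimethoxybenzaldehyde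
Conditions: BnBr, K2CO3, DMF, 60 °C
Reagents that add atoms: benzyl bromide, BrCc1ccccc1
Why: Williamson etherification of the phenoxide with a reactive benzylic halide is routine and installs the ether that later frees the C8 hydroxyl.

**Step 2**
Reactants: 2 2-(benzyloxy)-3,4-dimethoxybenzaldehyde
Product: 4 2-(benzyloxy)-3,4-dimethoxyphenol, via aryl formate 3 (not isolated)
Conditions: mCPBA, CH2Cl2, 0 °C to rt; then K2CO3 (cat.), MeOH, rt
Reagents that add atoms: 3-chloroperoxybenzoic acid (mCPBA), O=C(OO)c1cccc(Cl)c1
Why: Dakin-type Baeyer–Villiger oxidation, in which the electron-rich aryl group (ortho and para alkoxy) migrates in preference to hydride to give formate 3, which is methanolysed to the phenol.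

**Step 3**
Reactants: 4 2-(benzyloxy)-3,4-dimethoxyphenol
Product: 6 3-(benzyloxy)-2-hydroxy-4,5-dimethoxybenzaldehyde, via salicyl alcohol 5 (not isolated)
Conditions: MgCl2, Et3N, (CH2O)n, MeCN, reflux; aq. HCl work-up
Reagents that add atoms: paraformaldehyde (reacting as formaldehyde), C=O
Why: Magnesium-mediated ortho-formylation (Casnati–Skattebøl): the magnesium phenoxide delivers formaldehyde to the only free ortho position to give 5 as its magnesium salt, which is oxidised to the aldehyde by hydride transfer to a second formaldehyde.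

**Step 4**
Reactants: 6 3-(benzyloxy)-2-hydroxy-4,5-dimethoxybenzaldehyde
Product: 7 2,3-bis(benzyloxy)-4,5-dimethoxybenzaldehyde
Conditions: BnBr, K2CO3, DMF, 60 °C
Reagents that add atoms: benzyl bromide, BrCc1ccccc1
Why: Williamson etherification of the salicylaldehyde phenol, which masks the future O1 oxygen as a benzyl ether so that it is released together with the other two.

**Step 5**
Reactants: 7 2,3-bis(benzyloxy)-4,5-dimethoxybenzaldehyde
Product: 8 (E)-2,3-bis(benzyloxy)-4,5-dimethoxybenzaldehyde oxime
Conditions: NH2OH·HCl, NaOAc, EtOH–H2O, rt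
Reagents that add atoms: hydroxylamine hydrochloride, Cl.NO
Why: Condensation of an aryl aldehyde with hydroxylamine (oxime formation) should give the thermodynamically preferred E-aldoxime.

**Step 6**
Reactants: 8 (E)-2,3-bis(benzyloxy)-4,5-dimethoxybenzaldehyde oxime
Product: 9 (Z)-2,3-bis(benzyloxy)-N-hydroxy-4,5-dimethoxybenzenecarboximidoyl chloride
Conditions: NCS (1.05 equiv), DMF, 0 °C to rt; used crude
Reagents that add atoms: N-chlorosuccinimide, O=C1CCC(=O)N1Cl
Why: Chlorination of an aldoxime at the oxime carbon with NCS in DMF is the standard preparation of hydroximoyl chlorides and is well documented for polyalkoxybenzaldoximes.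

**Step 7**
Reactants: 10 3-hydroxy-4,5-dimethoxybenzaldehyde
Product: 11 3-(benzyloxy)-4,5-dimethoxybenzaldehyde
Conditions: BnBr, K2CO3, DMF, 60 °C
Reagents that add atoms: benzyl bromide, BrCc1ccccc1
Why: Williamson etherification protects the ring-B phenol as a benzyl ether that is removed in the same hydrogenolysis as the ring-A ethers.

**Step 8**
Reactants: 11 3-(benzyloxy)-4,5-dimethoxybenzaldehyde
Product: 12 1-(benzyloxy)-5-ethynyl-2,3-dimethoxybenzene
Conditions: dimethyl (1-diazo-2-oxopropyl)phosphonate, K2CO3, MeOH, rt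
Reagents that add atoms: dimethyl (1-diazo-2-oxopropyl)phosphonate, COP(=O)(OC)C(=[N+]=[N-])C(C)=O
Why: Ohira–Bestmann variant of the Seyferth–Gilbert homologation: the diazomethylphosphonate anion formed in situ olefinates the aldehyde, and loss of N2 followed by 1,2-hydride shift gives the terminal alkyne under mild base.

**Step 9**
Reactants: 9 (Z)-2,3-bis(benzyloxy)-N-hydroxy-4,5-dimethoxybenzenecarboximidoyl chloride; 12 1-(benzyloxy)-5-ethynyl-2,3-dimethoxybenzene
Product: 14 3-[2,3-bis(benzyloxy)-4,5-dimethoxyphenyl]-5-[3-(benzyloxy)-4,5-dimethoxyphenyl]isoxazole, via nitrile oxide 13 (not isolated)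
Conditions: Et3N (slow addition), 12 (1.3 equiv), CH2Cl2, 0 °C to rt
Reagents that add atoms: none
Why: Triethylamine removes HCl from 9 to release nitrile oxide 13, which adds across the terminal alkyne of 12 in a concerted, asynchronous (3+2) cycloaddition; the closest known reaction type is the Huisgen nitrile oxide–alkyne cycloaddition to 3,5-diarylisoxazoles. The five-membered isoxazole ring closes in this single intermolecular cycloaddition, the dipole carbon bonding to the terminal alkyne carbon (flavone C4–C3) and the dipole oxygen to the internal one (oxygen–C2). No stereocentre is created. The step needs regioselectivity for the 3,5- over the 3,4-diaryl isomer, which the monosubstituted alkyne secures because its unsubstituted terminus is both the less hindered end and the one that pairs best electronically with the nitrile oxide carbon. It also needs cycloaddition to outpace dimerisation of 13 to the furoxan, which is helped by slow addition of base, the excess of 12 and the ortho-benzyloxy group flanking the dipole.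

**Step 10**
Reactants: 14 3-[2,3-bis(benzyloxy)-4,5-dimethoxyphenyl]-5-[3-(benzyloxy)-4,5-dimethoxyphenyl]isoxazole
Product: 15 (Z)-3-amino-3-(2,3-dihydroxy-4,5-dimethoxyphenyl)-1-(3-hydroxy-4,5-dimethoxyphenyl)prop-2-en-1-one
Conditions: H2 (1 atm), 10% Pd/C, EtOAc–MeOH, rt; filtered under argon, used directly
Reagents that add atoms: none
Why: Catalytic hydrogenolysis cleaves the weak N–O bond of the isoxazole and the three benzyl ethers in one operation, and the resulting hydrogen-bonded Z-enaminone (a vinylogous amide) should resist further reduction.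

**Step 11**
Reactants: 15 (Z)-3-amino-3-(2,3-dihydroxy-4,5-dimethoxyphenyl)-1-(3-hydroxy-4,5-dimethoxyphenyl)prop-2-en-1-one
Product: 17 8-hydroxy-2-(3-hydroxy-4,5-dimethoxyphenyl)-6,7-dimethoxy-4H-chromen-4-one, via diketone 16 (not isolated)
Conditions: 2 M aq. HCl, EtOH, reflux, argon
Reagents that add atoms: water, O
Why: Acid hydrolysis of the enaminone gives β-diketone 16 (the C4 oxygen comes from water), and acid-catalysed cyclodehydration follows, the C8a hydroxyl adding 6-exo-trig to the C2 carbonyl as in the last stage of a Baker–Venkataraman flavone synthesis; the C8 hydroxyl cannot form a six-membered ring.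

**Compound list**
1 | 2-hydroxy-3,4-dimethoxybenzaldehyde | COc1ccc(C=O)c(O)c1OC | starting material
2 | 2-(benzyloxy)-3,4-dimethoxybenzaldehyde | COc1ccc(C=O)c(OCc2ccccc2)c1OC | intermediate
3 | 2-(benzyloxy)-3,4-dimethoxyphenyl formate | COc1ccc(OC=O)c(OCc2ccccc2)c1OC | intermediate
4 | 2-(benzyloxy)-3,4-dimethoxyphenol | COc1ccc(O)c(OCc2ccccc2)c1OC | intermediate
5 | 2-(benzyloxy)-6-(hydroxymethyl)-3,4-dimethoxyphenol | COc1cc(CO)c(O)c(OCc2ccccc2)c1OC | intermediate
6 | 3-(benzyloxy)-2-hydroxy-4,5-dimethoxybenzaldehyde | COc1cc(C=O)c(O)c(OCc2ccccc2)c1OC | intermediate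
7 | 2,3-bis(benzyloxy)-4,5-dimethoxybenzaldehyde | COc1cc(C=O)c(OCc2ccccc2)c(OCc2ccccc2)c1OC | intermediate
8 | (E)-2,3-bis(benzyloxy)-4,5-dimethoxybenzaldehyde oxime | COc1cc(/C=N/O)c(OCc2ccccc2)c(OCc2ccccc2)c1OC | intermediate
9 | (Z)-2,3-bis(benzyloxy)-N-hydroxy-4,5-dimethoxybenzenecarboximidoyl chloride | COc1cc(/C(Cl)=N/O)c(OCc2ccccc2)c(OCc2ccccc2)c1OC | intermediate
10 | 3-hydroxy-4,5-dimethoxybenzaldehyde | COc1cc(C=O)cc(O)c1OC | starting material
11 | 3-(benzyloxy)-4,5-dimethoxybenzaldehyde | COc1cc(C=O)cc(OCc2ccccc2)c1OC | intermediate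
12 | 1-(benzyloxy)-5-ethynyl-2,3-dimethoxybenzene | COc1cc(C#C)cc(OCc2ccccc2)c1OC | intermediate
13 | 2,3-bis(benzyloxy)-4,5-dimethoxybenzonitrile oxide | COc1cc(C#[N+][O-])c(OCc2ccccc2)c(OCc2ccccc2)c1OC | intermediate
14 | 3-[2,3-bis(benzyloxy)-4,5-dimethoxyphenyl]-5-[3-(benzyloxy)-4,5-dimethoxyphenyl]isoxazole | COc1cc(-c2cc(-c3cc(OC)c(OC)c(OCc4ccccc4)c3)on2)c(OCc2ccccc2)c(OCc2ccccc2)c1OC | intermediate
15 | (Z)-3-amino-3-(2,3-dihydroxy-4,5-dimethoxyphenyl)-1-(3-hydroxy-4,5-dimethoxyphenyl)prop-2-en-1-one | COc1cc(/C(N)=C/C(=O)c2cc(O)c(OC)c(OC)c2)c(O)c(O)c1OC | intermediate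
16 | 1-(2,3-dihydroxy-4,5-dimethoxyphenyl)-3-(3-hydroxy-4,5-dimethoxyphenyl)propane-1,3-dione | COc1cc(C(=O)CC(=O)c2cc(O)c(OC)c(OC)c2)c(O)c(O)c1OC | intermediate
17 | 8-hydroxy-2-(3-hydroxy-4,5-dimethoxyphenyl)-6,7-dimethoxy-4H-chromen-4-one | COc1cc(-c2cc(=O)c3cc(OC)c(OC)c(O)c3o2)cc(O)c1OC | target

**Step count**
Total: 11 steps. Longest linear sequence: 9 steps (steps 1–6, 9, 10, 11); the ring-B branch (steps 7–8) joins at step 9.

**Steps most likely to fail**

1. Step 9. Dimerisation of the nitrile oxide to the furoxan may outrun addition to the only moderately reactive aryl alkyne, and some 3,4-regioisomer may form. The fallback sets out from 11 and 9 and comes back at 14. Aldehyde 11 would be methylenated (Ph3PCH3Br, KOtBu, THF, Wittig) to 1-(benzyloxy)-5-ethenyl-2,3-dimethoxybenzene F1. Nitrile oxide 13, released from 9 with Et3N as before, should add faster to this styrene, with the 5-aryl regiochemistry typical of monosubstituted alkenes, to give racemic 3-[2,3-bis(benzyloxy)-4,5-dimethoxyphenyl]-5-[3-(benzyloxy)-4,5-dimethoxyphenyl]-4,5-dihydroisoxazole F2. Dehydrogenation with activated MnO2 in hot toluene would then return isoxazole 14.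

2. Step 6. Electrophilic chlorination of the one free position of ring A (para to a benzyloxy group, ortho to a methoxy group) may compete with chlorination at the oxime carbon. The fallback sets out from 8 (with 12) and comes back at 14. The chlorine source is removed altogether: oxime 8 would be oxidised with PhI(OAc)2 (a trivalent iodine reagent) in MeOH with catalytic TFA in the presence of alkyne 12, so that nitrile oxide 13 forms by oxidative dehydrogenation and is trapped at once to give 14. No compound outside the main list is formed (F0).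

3. Step 10. Debenzylation of the two adjacent ring-A ethers may be incomplete, the enaminone may be over-reduced, and the freed catechol may oxidise in air during handling. The fallback sets out from 14 and comes back at 15. The N–O bond alone would be cleaved with Mo(CO)6 in MeCN–H2O at reflux to give (Z)-3-amino-3-[2,3-bis(benzyloxy)-4,5-dimethoxyphenyl]-1-[3-(benzyloxy)-4,5-dimethoxyphenyl]prop-2-en-1-one F3. The three benzyl ethers would then be removed with BCl3 and pentamethylbenzene in CH2Cl2 at −78 °C, which should leave the methyl ethers intact (none sits ortho to a carbonyl), to give 15 for the acid step.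

**Further compounds**
F1 | step 9 | 1-(benzyloxy)-5-ethenyl-2,3-dimethoxybenzene | C=Cc1cc(OC)c(OC)c(OCc2ccccc2)c1
F2 | step 9 | racemic 3-[2,3-bis(benzyloxy)-4,5-dimethoxyphenyl]-5-[3-(benzyloxy)-4,5-dimethoxyphenyl]-4,5-dihydroisoxazole | COc1cc(C2=NOC(c3cc(OC)c(OC)c(OCc4ccccc4)c3)C2)c(OCc2ccccc2)c(OCc2ccccc2)c1OC
F0 | step 6 | none | none
F3 | step 10 | (Z)-3-amino-3-[2,3-bis(benzyloxy)-4,5-dimethoxyphenyl]-1-[3-(benzyloxy)-4,5-dimethoxyphenyl]prop-2-en-1-one | COc1cc(/C(N)=C/C(=O)c2cc(OC)c(OC)c(OCc3ccccc3)c2)c(OCc2ccccc2)c(OCc2ccccc2)c1OC
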